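**Assumption:** kuwanon B has no stereocentre and no stereogenic double bond (the SMILES carries no stereodescriptors), so it is achiral and no stereocontrol is needed.

## Retrosynthetic overview

1. Kuwanon B ⇐ 5,7-di-O-MOM / 2′-O-TBS flavone 14 by one global deprotection.
2. Key disconnection: C3–C4 (plus O1–C2) of the γ-pyrone. An aroyl radical from 2,4,6-tris(MOM-oxy)benzoic acid 6 adds to the aryl–alkyl alkyne 13, which already carries the prenyl group; radical-polar crossover then closes the ring onto an ortho MOM-ether oxygen.
3. Acid 6 ⇐ resorcinol: meta C–H oxygenation (Ir borylation/oxidation), then directed ortho-metalation/CO2.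
4. Alkyne 13 ⇐ resorcinol: C-acetylation, chromene annulation with prenal, methyl ketone → acetylide, prenyl bromide trap.
5. Ring order: both benzene rings come from resorcinol; the 2H-pyran (chromene) ring is made first (step 6); the γ-pyrone ring is made last (step 9).

## Route

**Step 1**
Reactants: 1 resorcinol
Product: 2 1,3-bis(methoxymethoxy)benzene
Conditions: MOMCl, i-Pr2NEt, CH2Cl2, 0 °C → rt
Reagents that add atoms: chloromethyl methyl ether, COCCl
Why: Williamson-type acetalisation of both phenols; MOM is inert to the borylation and later serves as the ortho-metalation director and the cyclising oxygen.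

**Step 2**
Reactants: 2 1,3-bis(methoxymethoxy)benzene
Product: 3 3,5-bis(methoxymethoxy)phenol
Conditions: B2pin2, [Ir(OMe)(cod)]2 (1.5 mol %), dtbpy, THF, 80 °C; then aq. H2O2, NaOH, 0 °C (one pot)
Reagents that add atoms: hydrogen peroxide, OO
Why: Sterically controlled Ir-catalysed C–H borylation of a 1,3-disubstituted arene occurs only at C5, and basic peroxide oxidation of the C–B bond leaves the MOM ethers intact.

**Step 3**
Reactants: 3 3,5-bis(methoxymethoxy)phenol
Product: 4 1,3,5-tris(methoxymethoxy)benzene
Conditions: NaH, MOMCl, DMF, 0 °C → rt
Reagents that add atoms: chloromethyl methyl ether, COCCl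
Why: Simple O-alkylation of the phenoxide gives the C3-symmetric ether, so all ring positions are equivalent for the next step.

**Step 4**
Reactants: 4 1,3,5-tris(methoxymethoxy)benzene; 5 carbon dioxide
Product: 6 2,4,6-tris(methoxymethoxy)benzoic acid
Conditions: n-BuLi, TMEDA, THF, 0 °C; CO2; aq. NaH2PO4 work-up (pH ≈ 5)
Reagents that add atoms: none
Why: Directed ortho-metalation between two MOM ethers and carboxylation of the aryllithium; the buffered work-up protects the acetals.

**Step 5**
Reactants: 1 resorcinol; 7 acetic acid
Product: 8 1-(2,4-dihydroxyphenyl)ethan-1-one (resacetophenone)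
Conditions: ZnCl2, AcOH, 145 °C
Reagents that add atoms: none
Why: Nencki reaction (ZnCl2-mediated Friedel–Crafts C-acylation) at C4 of resorcinol, ortho/para to the two hydroxyls.

**Step 6**
Reactants: 8 resacetophenone; 9 3-methylbut-2-enal (prenal)
Product: 10 1-(5-hydroxy-2,2-dimethyl-2H-chromen-6-yl)ethan-1-one
Conditions: pyridine, 140 °C, sealed tube
Reagents that add atoms: none
Why: Knoevenagel-type condensation at the carbon between the two oxygens, then oxa-6π-electrocyclisation through the free 4-OH; the chelated 2-OH stays free, which gives the angular chromene.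

**Step 7**
Reactants: 10 1-(5-hydroxy-2,2-dimethyl-2H-chromen-6-yl)ethan-1-one
Product: 11 1-[5-(tert-butyldimethylsilyloxy)-2,2-dimethyl-2H-chromen-6-yl]ethan-1-one
Conditions: TBSOTf, 2,6-lutidine, CH2Cl2, 0 °C → rt
Reagents that add atoms: tert-butyldimethylsilyl triflate, CC(C)(C)[Si](C)(C)OS(=O)(=O)C(F)(F)F
Why: Silylation of the hydrogen-bonded phenol; a silyl ether is chosen because it survives LDA/acetylide chemistry and has no weak C–H bond in a 1,5-relationship to the vinyl radical formed in step 9.

**Step 8**
Reactants: 11 the TBS-protected acetylchromene; 12 1-bromo-3-methylbut-2-ene (prenyl bromide)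
Product: 13 tert-butyl{[2,2-dimethyl-6-(5-methylhex-4-en-1-yn-1-yl)-2H-chromen-5-yl]oxy}dimethylsilane
Conditions: LDA (1.1 equiv), THF, −78 °C; ClP(O)(OEt)2; LDA (2.3 equiv), −78 °C → rt; then CuI (15 mol %), prenyl bromide, 0 °C → rt
Reagents that add atoms: none
Why: Negishi methyl-ketone-to-alkyne conversion (enol phosphate, β-elimination, lithium acetylide), followed by Cu-catalysed SN2 allylation of the acetylide at the primary carbon of prenyl bromide to give the skipped enyne.

**Step 9 (key step)**
Reactants: 6 2,4,6-tris(methoxymethoxy)benzoic acid (2 equiv); 13 the aryl alkyne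
Product: 14 2-[5-(tert-butyldimethylsilyloxy)-2,2-dimethyl-2H-chromen-6-yl]-5,7-bis(methoxymethoxy)-3-(3-methylbut-2-en-1-yl)-4H-chromen-4-one
Conditions: dimethyl dicarbonate, 2,6-lutidine, fac-Ir(ppy)3 (2 mol %), MeCN, 450 nm LEDs, rt, Ar
Reagents that add atoms: none
Why: Proposed new method: the mixed carbonic anhydride formed in situ from 6 is reduced by excited Ir(ppy)3 to the aroyl radical (known acyl-radical generation from ArCO2H/dimethyl dicarbonate), which adds to the alkyl-bearing alkyne carbon to give the linear α-aryl vinyl radical (C3–C4 bond); Ir(IV) oxidises this electron-rich radical to the vinyl cation, and an ortho MOM-ether oxygen closes the six-membered ring with loss of MeOCH2+ (O1–C2 bond), so the sequence is redox-neutral and uses no H-abstracting oxidant that would attack the prenyl or chromene groups; the closest known reactions are photoredox aroyl-radical/alkyne annulations to indenones and the polar domino acylation/oxa-cyclisation of o-alkoxybenzoyl chlorides with alkynes to chromones. Any β-methoxy enone formed by external capture of the cation should converge on the same chromone in step 10.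

**Step 10**
Reactants: 14 the protected flavone
Product: 15 kuwanon B
Conditions: 3 M aq. HCl/MeOH (1:4), 45 °C
Reagents that add atoms: none
Why: Acid-catalysed solvolysis removes both aryl MOM acetals and the aryl TBS ether in one operation; there is no hydroxyl positioned to cyclise onto the 3-prenyl group in a five- or six-membered ring, and comparable prenyl/chromene flavonoids are routinely unmasked this way.

## Compound list

1 | resorcinol | Oc1cccc(O)c1 | starting material
2 | 1,3-bis(methoxymethoxy)benzene | COCOc1cccc(OCOC)c1 | intermediate
3 | 3,5-bis(methoxymethoxy)phenol | COCOc1cc(O)cc(OCOC)c1 | intermediate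
4 | 1,3,5-tris(methoxymethoxy)benzene | COCOc1cc(OCOC)cc(OCOC)c1 | intermediate
5 | carbon dioxide | O=C=O | starting material
6 | 2,4,6-tris(methoxymethoxy)benzoic acid | COCOc1cc(OCOC)c(C(=O)O)c(OCOC)c1 | intermediate
7 | acetic acid | CC(=O)O | starting material
8 | 1-(2,4-dihydroxyphenyl)ethan-1-one | CC(=O)c1ccc(O)cc1O | intermediate
9 | 3-methylbut-2-enal | CC(C)=CC=O | starting material
10 | 1-(5-hydroxy-2,2-dimethyl-2H-chromen-6-yl)ethan-1-one | CC(=O)c1ccc2OC(C)(C)C=Cc2c1O | intermediate
11 | 1-[5-(tert-butyldimethylsilyloxy)-2,2-dimethyl-2H-chromen-6-yl]ethan-1-one | CC(=O)c1ccc2OC(C)(C)C=Cc2c1O[Si](C)(C)C(C)(C)C | intermediate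
12 | 1-bromo-3-methylbut-2-ene | CC(C)=CCBr | starting material
13 | tert-butyl{[2,2-dimethyl-6-(5-methylhex-4-en-1-yn-1-yl)-2H-chromen-5-yl]oxy}dimethylsilane | CC(C)=CCC#Cc1ccc2OC(C)(C)C=Cc2c1O[Si](C)(C)C(C)(C)C | intermediate
14 | 2-[5-(tert-butyldimethylsilyloxy)-2,2-dimethyl-2H-chromen-6-yl]-5,7-bis(methoxymethoxy)-3-(3-methylbut-2-en-1-yl)-4H-chromen-4-one | CC(C)=CCc1c(-c2ccc3OC(C)(C)C=Cc3c2O[Si](C)(C)C(C)(C)C)oc2cc(OCOC)cc(OCOC)c2c1=O | intermediate
15 | kuwanon B | CC(C)=CCc1c(-c2ccc3c(c2O)C=CC(C)(C)O3)oc2cc(O)cc(O)c2c1=O | target

## Summary

Total steps: 10. Longest linear sequence: 6 (steps 1–4, 9, 10 or steps 5–8, 9, 10).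

Steps most likely to fail, each with a fallback that changes the approach:

1. **Step 9.** The hindered, electron-rich mixed anhydride may be hard to reduce, addition to the electron-rich internal alkyne may be slow, and the vinyl radical may abstract hydrogen before it is oxidised. Fallback: build the pyrone by a polar route and move the radical C–C bond formation to C3–C1″. Couple the Weinreb amide of 6 with the lithium acetylide from step 8 (no prenyl quench) to give the ynone, cyclise with ICl (6-endo, loss of MOM) to the 3-iodoflavone, then install the prenyl group by radical allyl transfer to the C3 radical ((TMS)3SiH/AIBN with a 1,1-dimethylallyl sulfone).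
2. **Step 8.** Silyl migration in the ortho-silyloxy enolate or incomplete one-pot elimination/allylation could spoil the sequence. Fallback: start from the aldehyde instead of the ketone. Vilsmeier formylation of resorcinol, the same prenal chromenylation and silylation, Corey–Fuchs dibromo-olefination, then n-BuLi and a CuI/prenyl bromide quench give the same alkyne 13.
3. **Step 10.** Protic acid may hydrate or add across the electron-rich chromene or the prenyl alkene. Fallback: change the protecting-group plan so the end-game is fluoride-only. Use SEM ethers in place of MOM on ring A (same ortho-metalation/carboxylation and same ring-closing role in step 9) and remove SEM and TBS together with TBAF in THF/DMPU.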